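**Retrosynthetic overview**

- The target is traced back through esterification, oxidation, desilylation and deiodination to a 5-iodo-1,2-dioxane. That ring comes from 6-endo iodoperoxidation of a C3 hydroperoxide onto a Z-configured C5=C6 alkene, and the hydroperoxide comes from the C3 alcohol by triflate displacement with inversion.
- The strategy rests on the quaternary peroxide carbon C6 of the 1,2-dioxane (ring O1–O2–C3–C4–C5–C6). It carries a methyl group, the CH2CH2 arm (C7–C8) to ring A and the C5–C4–C3 chain, which is the substitution pattern of a Z-trisubstituted alkene C5=C6.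
- Key disconnection: the C7–C6 bond (alkylcopper adds across propyne) and the C5–C4 bond (the alkenylcopper opens a chiral terminal epoxide), both made in one operation.
- The ring A bromide comes from β-cyclocitral: Sharpless epoxidation sets the tertiary carbinol, a one-carbon homologation follows, and an aluminium amide epoxide-to-allylic-alcohol isomerisation unveils the exocyclic methylene. The epoxide comes from (Z)-but-2-ene-1,4-diol by Sharpless epoxidation and Me3Al opening.
- Ring order: ring A is present from the start, the oxirane of the C1–C4 fragment is opened in the key step, and the 1,2-dioxane is closed last.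

Key step: step 13

Remark on numbering: atoms are numbered along the chain of the target, C1 (ester carbon) to C8 (CH2 on ring A). The 1,2-dioxane is numbered O1–O2–C3–C4–C5–C6, with the side chain on C3 and the quaternary carbon as C6. The oxabicycles of the ring A series keep their own bicyclic numbering.

Assumption: the facial rule of the Sharpless epoxidation established for primary allylic alcohols is taken to hold for the tetrasubstituted alcohol 2, so that D-(−)-tartrate gives the (1R,6R)-epoxide.

**Ring A bromide**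

Step 1
Reactants: 1 β-cyclocitral (2,6,6-trimethylcyclohex-1-ene-1-carbaldehyde)
Product: 2 β-cyclogeraniol, (2,6,6-trimethylcyclohex-1-en-1-yl)methanol
Conditions: NaBH4, MeOH, 0 °C
Reagents that add atoms: none
Why: Borohydride 1,2-reduction of the hindered enal should give the allylic alcohol, the tetrasubstituted alkene being inert to hydride.

Step 2
Reactants: 2 β-cyclogeraniol
Product: 3 [(1R,6R)-2,2,6-trimethyl-7-oxabicyclo[4.1.0]heptan-1-yl]methanol
Conditions: Ti(OiPr)4 (cat.), D-(−)-diethyl tartrate (cat.), t-BuOOH, 4 Å MS, CH2Cl2, −20 °C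
Reagents that add atoms: tert-butyl hydroperoxide, CC(C)(C)OO
Why: Sharpless asymmetric epoxidation, in which the titanium tartrate complex bound to the allylic hydroxyl delivers oxygen to one face of the tetrasubstituted alkene, D-(−)-tartrate being chosen so that the C1–O bond has the sense of the (S)-carbinol of ring A.

Step 3
Reactants: 3 epoxy alcohol
Product: 4 (1S,6R)-2,2,6-trimethyl-7-oxabicyclo[4.1.0]heptane-1-carbaldehyde
Conditions: Dess–Martin periodinane, pyridine, CH2Cl2, 0 °C → rt
Reagents that add atoms: none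
Why: Dess–Martin oxidation under buffered conditions should spare the acid-sensitive epoxide, and the quaternary α-carbon cannot epimerise.

Step 4
Reactants: 4 epoxy aldehyde
Product: 5 (1S,6R)-1-ethenyl-2,2,6-trimethyl-7-oxabicyclo[4.1.0]heptane
Conditions: Ph3PCH3Br, KN(SiMe3)2, THF, 0 °C → rt
Reagents that add atoms: methyltriphenylphosphonium bromide, C[P+](c1ccccc1)(c1ccccc1)c1ccccc1.[Br-]
Why: Wittig methylenation of a non-enolisable aldehyde by the unstabilised ylide should proceed without touching the epoxide.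

Step 5
Reactants: 5 vinyl epoxide
Product: 7 2-[(1S,6R)-2,2,6-trimethyl-7-oxabicyclo[4.1.0]heptan-1-yl]ethan-1-ol, via the B-alkyl-9-BBN adduct 6 (not isolated)
Conditions: 9-BBN, THF, 0 °C → rt; then NaOH, H2O2, 0 °C
Reagents that add atoms: hydrogen peroxide, OO
Why: Anti-Markovnikov hydroboration–oxidation of the only alkene present, where the weakly Lewis acidic and bulky 9-BBN should leave the hindered tetrasubstituted epoxide intact.

Step 6
Reactants: 7 epoxy ethanol
Product: 8 (1S)-1-(2-hydroxyethyl)-2,2-dimethyl-6-methylidenecyclohexan-1-ol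
Conditions: diethylaluminium 2,2,6,6-tetramethylpiperidide (from lithium 2,2,6,6-tetramethylpiperidide and Et2AlCl, 4 equiv), toluene, 0 °C → rt
Reagents that add atoms: none
Why: Aluminium amide epoxide-to-allylic-alcohol isomerisation by syn β-elimination through a cyclic transition state should remove a proton from the least hindered position (the C6 methyl group), so that the C6–O bond breaks, the exocyclic methylene forms and the C1–O stereocentre is untouched.

Step 7
Reactants: 8 diol
Product: 9 (1S)-1-(2-bromoethyl)-2,2-dimethyl-6-methylidenecyclohexan-1-ol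
Conditions: CBr4, PPh3, 2,6-lutidine, CH2Cl2, 0 °C
Reagents that add atoms: carbon tetrabromide, BrC(Br)(Br)Br
Why: Appel bromination should select the primary hydroxyl, since the tertiary allylic hydroxyl flanked by two fully substituted carbons cannot form the alkoxyphosphonium ion at a useful rate.

Step 8
Reactants: 9 bromo alcohol
Product: 10 {[(1S)-1-(2-bromoethyl)-2,2-dimethyl-6-methylidenecyclohexyl]oxy}triethylsilane
Conditions: Et3SiOTf, 2,6-lutidine, CH2Cl2, −78 → 0 °C
Reagents that add atoms: triethylsilyl trifluoromethanesulfonate, CC[Si](CC)(CC)OS(=O)(=O)C(F)(F)F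
Why: Silylation with a silyl triflate is reactive enough for the hindered tertiary alcohol and gives an ether that tolerates organomagnesium and organocopper reagents.

**Epoxide fragment**

Step 9
Reactants: 11 (Z)-but-2-ene-1,4-diol
Product: 12 (2Z)-4-{[tert-butyl(dimethyl)silyl]oxy}but-2-en-1-ol
Conditions: NaH (1 equiv), THF, 0 °C; t-BuMe2SiCl
Reagents that add atoms: tert-butyldimethylsilyl chloride, CC(C)(C)[Si](C)(C)Cl
Why: Monosilylation of a symmetric diol through its sparingly soluble monosodium alkoxide should favour the mono-ether.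

Step 10
Reactants: 12 monosilyl ether
Product: 13 [(2R,3S)-3-({[tert-butyl(dimethyl)silyl]oxy}methyl)oxiran-2-yl]methanol
Conditions: Ti(OiPr)4, D-(−)-diethyl tartrate, t-BuOOH, 4 Å MS, CH2Cl2, −20 °C
Reagents that add atoms: tert-butyl hydroperoxide, CC(C)(C)OO
Why: Sharpless asymmetric epoxidation of the Z-allylic alcohol, where D-(−)-tartrate directs oxygen to the face that gives the (2R,3S)-cis-epoxide, and any minor enantiomer from this slower substrate class becomes a separable diastereomer after the fragment union.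

Step 11
Reactants: 13 epoxy alcohol
Product: 14 (2S,3R)-4-{[tert-butyl(dimethyl)silyl]oxy}-3-methylbutane-1,2-diol
Conditions: Me3Al (3 equiv), hexane/CH2Cl2, 0 °C → rt
Reagents that add atoms: trimethylaluminium, C[Al](C)C
Why: Trialkylaluminium opening of a 2,3-epoxy alcohol, in which the aluminium alkoxide chelate directs methyl transfer to C3 with inversion, should set the methyl stereocentre syn to the retained C2 hydroxyl.

Step 12
Reactants: 14 diol
Product: 16 tert-butyl(dimethyl){(2R)-2-[(2S)-oxiran-2-yl]propoxy}silane, via the primary tosylate 15 (not isolated)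
Conditions: TsCl, Et3N, Bu2SnO (cat.), CH2Cl2, 0 °C; then K2CO3, MeOH, 0 °C
Reagents that add atoms: none
Why: Selective sulfonylation of the primary hydroxyl through the stannylene acetal, followed by intramolecular Williamson closure (3-exo-tet), should form the terminal epoxide with retention at the carbinol carbon and faster than any silyl migration.

**Fragment union**

Step 13
Reactants: 10 ring A bromide (1.5 equiv), 17 propyne, 16 epoxide
Product: 21 (2R,3R,5Z)-1-{[tert-butyl(dimethyl)silyl]oxy}-8-{(1S)-2,2-dimethyl-6-methylidene-1-[(triethylsilyl)oxy]cyclohexyl}-2,6-dimethyloct-5-en-3-ol, via Grignard reagent 18 (not isolated), via alkylcopper reagent 19 (not isolated), via Z-alkenylcopper reagent 20 (not isolated)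
Conditions: 10, Mg, Et2O, 35 °C; CuBr·SMe2, Et2O/Me2S, −45 °C; 17 (excess), −25 °C, 48 h; hex-1-ynyllithium, HMPA, −78 °C; 16, −78 → 0 °C; aq NH4Cl
Reagents that add atoms: none
Why: The alkylcopper reagent 19, formed from Grignard reagent 18 and CuBr·SMe2, adds across propyne through a four-centre syn transition state that places the alkyl group on the internal carbon (C7–C6 bond) and copper on the terminal carbon, so the ring A arm and copper are cis in 20. Hex-1-ynyllithium then converts 20 into a mixed lithium cuprate whose alkenyl–copper bond opens epoxide 16 by SN2 attack at the unsubstituted CH2 (C5–C4 bond) with retention of the alkene geometry. The closest known reaction type is the carbocupration of terminal alkynes by alkylcopper–magnesium halide reagents, followed by alkylation of the derived alkenylcuprate with a monosubstituted epoxide. No ring is closed and no stereocentre is created: C2 and C3 come unchanged from 16 (C3 is deliberately epimeric to the target, for the later inversion) and the ring A carbinol comes from 10. The step needs regioselective and syn-specific carbometalation, secured by the concerted addition to unhindered methylacetylene and the configurational stability of the alkenylcopper at low temperature, and regioselective epoxide opening, secured by the α-branch that shields the substituted oxirane carbon. The silyl ethers, the exocyclic alkene and the non-transferable alkynyl ligand should be inert under these conditions.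

**Peroxide installation and endgame**

Step 14
Reactants: 21 Z-homoallylic alcohol
Product: 22 (2R,3R,5Z)-1-{[tert-butyl(dimethyl)silyl]oxy}-8-{(1S)-2,2-dimethyl-6-methylidene-1-[(triethylsilyl)oxy]cyclohexyl}-2,6-dimethyloct-5-en-3-yl trifluoromethanesulfonate
Conditions: Tf2O, 2,6-lutidine, CH2Cl2, −78 °C; cold filtration, used at once
Reagents that add atoms: trifluoromethanesulfonic anhydride, O=S(=O)(OS(=O)(=O)C(F)(F)F)C(F)(F)F
Why: O-Sulfonylation forms the leaving group with retention at C3, and the low temperature and immediate use should limit ionisation of the homoallylic triflate.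

Step 15
Reactants: 23 2,3-dimethylbut-2-ene
Product: 24 2-methoxypropan-2-yl hydroperoxide
Conditions: O3, MeOH/CH2Cl2, −78 °C
Reagents that add atoms: ozone, [O-][O+]=O; methanol, CO
Why: Ozonolysis of the tetrasubstituted alkene, with trapping of the Criegee carbonyl oxide by methanol, should give the hydroperoxy ketal, a protected form of H2O2 with one nucleophilic oxygen.

Step 16
Reactants: 22 triflate, 24 2-methoxypropan-2-yl hydroperoxide
Product: 25 tert-butyl{[(2R,3S,5Z)-8-{(1S)-2,2-dimethyl-6-methylidene-1-[(triethylsilyl)oxy]cyclohexyl}-3-[(2-methoxypropan-2-yl)peroxy]-2,6-dimethyloct-5-en-1-yl]oxy}dimethylsilane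
Conditions: 24, KOt-Bu, THF, 0 °C; then 22, −78 → 0 °C
Reagents that add atoms: none
Why: SN2 displacement of a secondary triflate by a peroxide anion, a strong nucleophile of low basicity, should install the C3–O–O bond with inversion, giving the (3S) configuration of the target.

Step 17
Reactants: 25 monoperoxyketal
Product: 26 (2R,3S,5Z)-1-{[tert-butyl(dimethyl)silyl]oxy}-8-{(1S)-2,2-dimethyl-6-methylidene-1-[(triethylsilyl)oxy]cyclohexyl}-2,6-dimethyloct-5-en-3-yl hydroperoxide
Conditions: AcOH/THF/H2O, 0 °C → rt
Reagents that add atoms: none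
Why: Acid-catalysed hydrolysis of the very labile acetone-derived peroxyketal should free the hydroperoxide under conditions that the primary silyl ether and the hindered tertiary silyl ether withstand.

Step 18
Reactants: 26 hydroperoxide
Product: 27 tert-butyl{(2R)-2-[(3S,5S,6S)-6-(2-{(1S)-2,2-dimethyl-6-methylidene-1-[(triethylsilyl)oxy]cyclohexyl}ethyl)-5-iodo-6-methyl-1,2-dioxan-3-yl]propoxy}dimethylsilane
Conditions: N-iodosuccinimide, CH2Cl2, −40 → 0 °C, dark
Reagents that add atoms: N-iodosuccinimide, O=C1CCC(=O)N1I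
Why: Electrophilic 6-endo iodoperoxidation, in which the iodonium ion forms on the more nucleophilic trisubstituted alkene and the hydroperoxide attacks tertiary C6 anti to iodine through a chair with the C3 side chain equatorial, so that with the Z-alkene the methyl group ends equatorial and the ring A arm axial, which is the C6 configuration of the target.

Step 19
Reactants: 27 iodo-dioxane
Product: 28 tert-butyl{(2R)-2-[(3S,6R)-6-(2-{(1S)-2,2-dimethyl-6-methylidene-1-[(triethylsilyl)oxy]cyclohexyl}ethyl)-6-methyl-1,2-dioxan-3-yl]propoxy}dimethylsilane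
Conditions: Bu3SnH (excess, ≥1 M), Et3B/air (cat.), toluene, 0 °C
Reagents that add atoms: none
Why: Radical-chain hydrodeiodination, where the high stannane concentration and low temperature should let hydrogen transfer to the C5 radical outrun its β-scission onto the peroxide bond.

Step 20
Reactants: 28 bis-silyl ether
Product: 29 (2R)-2-[(3S,6R)-6-{2-[(1S)-1-hydroxy-2,2-dimethyl-6-methylidenecyclohexyl]ethyl}-6-methyl-1,2-dioxan-3-yl]propan-1-ol
Conditions: HF·pyridine, pyridine, THF, 0 °C → rt
Reagents that add atoms: none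
Why: Fluoride-mediated desilylation under buffered, non-basic conditions should remove both silyl groups without base-induced fragmentation of the 1,2-dioxane or ionisation of the tertiary allylic alcohol.

Step 21
Reactants: 29 diol
Product: 31 (2S)-2-[(3S,6R)-6-{2-[(1S)-1-hydroxy-2,2-dimethyl-6-methylidenecyclohexyl]ethyl}-6-methyl-1,2-dioxan-3-yl]propanoic acid, via the aldehyde 30 (not isolated)
Conditions: TEMPO (cat.), PhI(OAc)2, MeCN/H2O, rt
Reagents that add atoms: water, O
Why: Oxoammonium (TEMPO) oxidation takes the primary alcohol through the aldehyde hydrate to the acid under near-neutral conditions, which should leave the tertiary alcohol, the peroxide and the C2 stereocentre untouched.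

Step 22
Reactants: 31 acid
Product: 32 methyl (2S)-2-[(3S,6R)-6-{2-[(1S)-1-hydroxy-2,2-dimethyl-6-methylidenecyclohexyl]ethyl}-6-methyl-1,2-dioxan-3-yl]propanoate (target)
Conditions: Me3SiCHN2, MeOH/toluene, 0 °C
Reagents that add atoms: trimethylsilyldiazomethane, C[Si](C)(C)C=[N+]=[N-]
Why: Esterification with a diazoalkane methylates only the carboxylic acid, without base or strong acid.

**Compound list**

1 | β-cyclocitral, 2,6,6-trimethylcyclohex-1-ene-1-carbaldehyde | CC1=C(C=O)C(C)(C)CCC1 | starting material
2 | β-cyclogeraniol, (2,6,6-trimethylcyclohex-1-en-1-yl)methanol | CC1=C(CO)C(C)(C)CCC1 | intermediate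
3 | [(1R,6R)-2,2,6-trimethyl-7-oxabicyclo[4.1.0]heptan-1-yl]methanol | OC[C@@]12O[C@]1(C)CCCC2(C)C | intermediate
4 | (1S,6R)-2,2,6-trimethyl-7-oxabicyclo[4.1.0]heptane-1-carbaldehyde | O=C[C@@]12O[C@]1(C)CCCC2(C)C | intermediate
5 | (1S,6R)-1-ethenyl-2,2,6-trimethyl-7-oxabicyclo[4.1.0]heptane | C=C[C@@]12O[C@]1(C)CCCC2(C)C | intermediate
6 | 9-{2-[(1S,6R)-2,2,6-trimethyl-7-oxabicyclo[4.1.0]heptan-1-yl]ethyl}-9-borabicyclo[3.3.1]nonane | C1CCC2CCCC1B2CC[C@@]12O[C@]1(C)CCCC2(C)C | intermediate
7 | 2-[(1S,6R)-2,2,6-trimethyl-7-oxabicyclo[4.1.0]heptan-1-yl]ethan-1-ol | OCC[C@@]12O[C@]1(C)CCCC2(C)C | intermediate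
8 | (1S)-1-(2-hydroxyethyl)-2,2-dimethyl-6-methylidenecyclohexan-1-ol | C=C1CCCC(C)(C)[C@@]1(O)CCO | intermediate
9 | (1S)-1-(2-bromoethyl)-2,2-dimethyl-6-methylidenecyclohexan-1-ol | C=C1CCCC(C)(C)[C@@]1(O)CCBr | intermediate
10 | {[(1S)-1-(2-bromoethyl)-2,2-dimethyl-6-methylidenecyclohexyl]oxy}triethylsilane | C=C1CCCC(C)(C)[C@@]1(O[Si](CC)(CC)CC)CCBr | intermediate
11 | (Z)-but-2-ene-1,4-diol | OC/C=C\CO | starting material
12 | (2Z)-4-{[tert-butyl(dimethyl)silyl]oxy}but-2-en-1-ol | OC/C=C\CO[Si](C)(C)C(C)(C)C | intermediate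
13 | [(2R,3S)-3-({[tert-butyl(dimethyl)silyl]oxy}methyl)oxiran-2-yl]methanol | OC[C@H]1O[C@H]1CO[Si](C)(C)C(C)(C)C | intermediate
14 | (2S,3R)-4-{[tert-butyl(dimethyl)silyl]oxy}-3-methylbutane-1,2-diol | OC[C@@H](O)[C@H](C)CO[Si](C)(C)C(C)(C)C | intermediate
15 | (2S,3R)-4-{[tert-butyl(dimethyl)silyl]oxy}-2-hydroxy-3-methylbutyl 4-methylbenzenesulfonate | Cc1ccc(cc1)S(=O)(=O)OC[C@@H](O)[C@H](C)CO[Si](C)(C)C(C)(C)C | intermediate
16 | tert-butyl(dimethyl){(2R)-2-[(2S)-oxiran-2-yl]propoxy}silane | [C@@H]1(CO1)[C@H](C)CO[Si](C)(C)C(C)(C)C | intermediate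
17 | propyne | CC#C | starting material
18 | 2-{(1S)-2,2-dimethyl-6-methylidene-1-[(triethylsilyl)oxy]cyclohexyl}ethylmagnesium bromide | C=C1CCCC(C)(C)[C@@]1(O[Si](CC)(CC)CC)CC[Mg]Br | intermediate
19 | 2-{(1S)-2,2-dimethyl-6-methylidene-1-[(triethylsilyl)oxy]cyclohexyl}ethylcopper (as its MgBr2·SMe2 complex) | C=C1CCCC(C)(C)[C@@]1(O[Si](CC)(CC)CC)CC[Cu] | intermediate
20 | (1Z)-4-{(1S)-2,2-dimethyl-6-methylidene-1-[(triethylsilyl)oxy]cyclohexyl}-2-methylbut-1-en-1-ylcopper | C=C1CCCC(C)(C)[C@@]1(O[Si](CC)(CC)CC)CC/C(C)=C\[Cu] | intermediate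
21 | (2R,3R,5Z)-1-{[tert-butyl(dimethyl)silyl]oxy}-8-{(1S)-2,2-dimethyl-6-methylidene-1-[(triethylsilyl)oxy]cyclohexyl}-2,6-dimethyloct-5-en-3-ol | C=C1CCCC(C)(C)[C@@]1(O[Si](CC)(CC)CC)CC/C(C)=C\C[C@H]([C@H](C)CO[Si](C)(C)C(C)(C)C)O | intermediate
22 | (2R,3R,5Z)-1-{[tert-butyl(dimethyl)silyl]oxy}-8-{(1S)-2,2-dimethyl-6-methylidene-1-[(triethylsilyl)oxy]cyclohexyl}-2,6-dimethyloct-5-en-3-yl trifluoromethanesulfonate | C=C1CCCC(C)(C)[C@@]1(O[Si](CC)(CC)CC)CC/C(C)=C\C[C@H]([C@H](C)CO[Si](C)(C)C(C)(C)C)OS(=O)(=O)C(F)(F)F | intermediate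
23 | 2,3-dimethylbut-2-ene | CC(C)=C(C)C | starting material
24 | 2-methoxypropan-2-yl hydroperoxide | COC(C)(C)OO | intermediate
25 | tert-butyl{[(2R,3S,5Z)-8-{(1S)-2,2-dimethyl-6-methylidene-1-[(triethylsilyl)oxy]cyclohexyl}-3-[(2-methoxypropan-2-yl)peroxy]-2,6-dimethyloct-5-en-1-yl]oxy}dimethylsilane | C=C1CCCC(C)(C)[C@@]1(O[Si](CC)(CC)CC)CC/C(C)=C\C[C@@H]([C@H](C)CO[Si](C)(C)C(C)(C)C)OOC(C)(C)OC | intermediate
26 | (2R,3S,5Z)-1-{[tert-butyl(dimethyl)silyl]oxy}-8-{(1S)-2,2-dimethyl-6-methylidene-1-[(triethylsilyl)oxy]cyclohexyl}-2,6-dimethyloct-5-en-3-yl hydroperoxide | C=C1CCCC(C)(C)[C@@]1(O[Si](CC)(CC)CC)CC/C(C)=C\C[C@@H]([C@H](C)CO[Si](C)(C)C(C)(C)C)OO | intermediate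
27 | tert-butyl{(2R)-2-[(3S,5S,6S)-6-(2-{(1S)-2,2-dimethyl-6-methylidene-1-[(triethylsilyl)oxy]cyclohexyl}ethyl)-5-iodo-6-methyl-1,2-dioxan-3-yl]propoxy}dimethylsilane | C=C1CCCC(C)(C)[C@@]1(O[Si](CC)(CC)CC)CC[C@@]1(C)[C@@H](I)C[C@@H]([C@H](C)CO[Si](C)(C)C(C)(C)C)OO1 | intermediate
28 | tert-butyl{(2R)-2-[(3S,6R)-6-(2-{(1S)-2,2-dimethyl-6-methylidene-1-[(triethylsilyl)oxy]cyclohexyl}ethyl)-6-methyl-1,2-dioxan-3-yl]propoxy}dimethylsilane | C=C1CCCC(C)(C)[C@@]1(O[Si](CC)(CC)CC)CC[C@@]1(C)CC[C@@H]([C@H](C)CO[Si](C)(C)C(C)(C)C)OO1 | intermediate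
29 | (2R)-2-[(3S,6R)-6-{2-[(1S)-1-hydroxy-2,2-dimethyl-6-methylidenecyclohexyl]ethyl}-6-methyl-1,2-dioxan-3-yl]propan-1-ol | C=C1CCCC(C)(C)[C@@]1(O)CC[C@@]1(C)CC[C@@H]([C@H](C)CO)OO1 | intermediate
30 | (2S)-2-[(3S,6R)-6-{2-[(1S)-1-hydroxy-2,2-dimethyl-6-methylidenecyclohexyl]ethyl}-6-methyl-1,2-dioxan-3-yl]propanal | C=C1CCCC(C)(C)[C@@]1(O)CC[C@@]1(C)CC[C@@H]([C@H](C)C=O)OO1 | intermediate
31 | (2S)-2-[(3S,6R)-6-{2-[(1S)-1-hydroxy-2,2-dimethyl-6-methylidenecyclohexyl]ethyl}-6-methyl-1,2-dioxan-3-yl]propanoic acid | C=C1CCCC(C)(C)[C@@]1(O)CC[C@@]1(C)CC[C@@H]([C@H](C)C(=O)O)OO1 | intermediate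
32 | methyl (2S)-2-[(3S,6R)-6-{2-[(1S)-1-hydroxy-2,2-dimethyl-6-methylidenecyclohexyl]ethyl}-6-methyl-1,2-dioxan-3-yl]propanoate | C=C1CCCC(C)(C)[C@@]1(O)CC[C@@]1(C)CC[C@@H]([C@H](C)C(=O)OC)OO1 | target

**Step count and risks**

Total step count: 22. Longest linear sequence: 17 steps (steps 1–8, 13, 14, 16–22).

The three steps most likely to fail:

Step 16 (peroxide displacement). Elimination of triflate toward the allylic C4 hydrogens, or ionisation of the homoallylic triflate with participation of the C5=C6 alkene, may outrun bimolecular attack of the peroxide anion at a secondary carbon that has a branched neighbour. The fallback makes the C3–O bond intramolecularly and sets out from alcohol 21. Mesylation (MsCl, Et3N, CH2Cl2, 0 °C) should give, with retention, the mesylate F1. N-Iodosuccinimide with anhydrous ethereal H2O2 (Et2O, −20 °C) should then add iodine and a hydroperoxy group across the C5=C6 alkene in the Markovnikov and anti sense to give the tertiary β-iodo hydroperoxide F2, formed together with its C5,C6-diastereomer because nothing controls the alkene face. Cs2CO3 in DMF at 0 °C should close the 1,2-dioxane by six-membered intramolecular displacement of the mesylate with inversion at C3. The sequence comes back to the route at iodo-dioxane 27 after chromatographic removal of the diastereomer; the price is the loss of facial control at C6.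

Step 18 (iodoperoxidation). Closure in the 5-exo mode to a 1,2-dioxolane, attack of the iodonium source on the exocyclic alkene of ring A, or closure through the chair with the C3 substituent axial would erode regio-, chemo- or diastereoselectivity. The fallback replaces halocyclisation by epoxide opening, with reagent control of C6, and sets out from peroxyketal 25. Shi epoxidation (fructose-derived ketone or its enantiomer, KHSO5, K2CO3 buffer, MeCN/dimethoxymethane/H2O, 0 °C; the catalyst enantiomer is the one that places oxygen on the alkene face opposite to the future C6–O1 bond) should give the epoxy peroxyketal F3. Camphorsulfonic acid in wet CH2Cl2 should release the epoxy hydroperoxide F4, which should close at once by 6-endo attack on the tertiary epoxide carbon with inversion to give the 5-hydroxy-1,2-dioxane F5. Barton–McCombie deoxygenation (1,1'-thiocarbonyldiimidazole, then Bu3SnH, Et3B/air) through the imidazolylthiocarbonate F6 removes the C5 hydroxyl. The sequence comes back to the route at dioxane 28.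

Step 13 (three-component union). The alkenylcopper intermediate may be protonated or decompose before it opens the α-branched epoxide, so that the union stops at the two-component stage. The fallback makes the same two bonds in two operations and sets out from bromide 10 and propyne 17. The carbocupration is run as in step 13 and the alkenylcopper 20 is quenched with I2 to give, with retention, the Z-alkenyl iodide F7. Iodine–lithium exchange (t-BuLi, 2 equiv, Et2O, −78 °C) should give the alkenyllithium F8, which with BF3·OEt2 at −78 °C should open epoxide 16 at its CH2 terminus. The sequence comes back to the route at alcohol 21.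

**Further compounds**

F1 | step 16 | (2R,3R,5Z)-1-{[tert-butyl(dimethyl)silyl]oxy}-8-{(1S)-2,2-dimethyl-6-methylidene-1-[(triethylsilyl)oxy]cyclohexyl}-2,6-dimethyloct-5-en-3-yl methanesulfonate | C=C1CCCC(C)(C)[C@@]1(O[Si](CC)(CC)CC)CC/C(C)=C\C[C@H]([C@H](C)CO[Si](C)(C)C(C)(C)C)OS(C)(=O)=O
F2 | step 16 | 6-hydroperoxy-5-iodo analogue of F1 (saturated chain, C5 and C6 configured as in 27, C3 mesylate retained) | C=C1CCCC(C)(C)[C@@]1(O[Si](CC)(CC)CC)CC[C@](C)(OO)[C@@H](I)C[C@H]([C@H](C)CO[Si](C)(C)C(C)(C)C)OS(C)(=O)=O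
F3 | step 18 | 5,6-epoxide of peroxyketal 25 (cis-epoxide, oxygen on the face opposite to the future C6–O1 bond) | C=C1CCCC(C)(C)[C@@]1(O[Si](CC)(CC)CC)CC[C@@]1(C)O[C@H]1C[C@@H]([C@H](C)CO[Si](C)(C)C(C)(C)C)OOC(C)(C)OC
F4 | step 18 | 5,6-epoxy C3 hydroperoxide (F3 without the 2-methoxypropan-2-yl group) | C=C1CCCC(C)(C)[C@@]1(O[Si](CC)(CC)CC)CC[C@@]1(C)O[C@H]1C[C@@H]([C@H](C)CO[Si](C)(C)C(C)(C)C)OO
F5 | step 18 | 5-hydroxy analogue of dioxane 28 (hydroxyl in the position of the iodine of 27) | C=C1CCCC(C)(C)[C@@]1(O[Si](CC)(CC)CC)CC[C@@]1(C)[C@@H](O)C[C@@H]([C@H](C)CO[Si](C)(C)C(C)(C)C)OO1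
F6 | step 18 | O-(1H-imidazol-1-ylcarbonothioyl) derivative of F5 | C=C1CCCC(C)(C)[C@@]1(O[Si](CC)(CC)CC)CC[C@@]1(C)[C@@H](OC(=S)n2ccnc2)C[C@@H]([C@H](C)CO[Si](C)(C)C(C)(C)C)OO1
F7 | step 13 | triethyl({(1S)-1-[(3Z)-4-iodo-3-methylbut-3-en-1-yl]-2,2-dimethyl-6-methylidenecyclohexyl}oxy)silane | C=C1CCCC(C)(C)[C@@]1(O[Si](CC)(CC)CC)CC/C(C)=C\I
F8 | step 13 | (1Z)-4-{(1S)-2,2-dimethyl-6-methylidene-1-[(triethylsilyl)oxy]cyclohexyl}-2-methylbut-1-en-1-yllithium | C=C1CCCC(C)(C)[C@@]1(O[Si](CC)(CC)CC)CC/C(C)=C\[Li]
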